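## Retrosynthetic overview

1. Target 34 ⇐ hydrogenolysis of penta-ether 33 ⇐ ionic hydrogenation of carbinol 31 ⇐ C6-aryllithium from bromo-flavan-3-ol 29 + (S)-flavanone 15. The interflavan C4–C6 bond is made last, and the bromine placed early fixes the 4→6 regiochemistry.
2. 29 ⇐ 5→6 ring expansion (1,2-aryl shift through a phenonium ion) of the cis-3-(hydroxymethyl)-2-aryl-2,3-dihydrobenzofuran 26.
3. 26 ⇐ ester 25 ⇐ Rh2(R-PTTL)4-catalysed benzylic C–H insertion of aryl diazoacetate 24 ⇐ iodide 22 + ethyl diazoacetate 23; 22 ⇐ phenol 20 (resorcinol → 2-bromoresorcinol → C–H borylation/oxidation) + benzyl alcohol 8.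
4. 15 ⇐ asymmetric conjugate arylation ([Rh(OH)(cod)]2 catalyst) of chromone 14 (resorcinol + 3-chloropropanoic acid) with boronic acid 5; both B rings come from 4-bromophenol.
5. Ring order: upper ring C (step 4), lower furan ring (step 14), its expansion to lower ring C (step 16), then union of the two flavan units (steps 17 and 18).

Assumption: the antipodes of the chiral catalysts named in steps 7 and 14 are those that give the configurations drawn; if the sense of induction is the opposite one, the mirror-image ligand is used.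

## Route

Step 1
Reactants: 1 4-bromophenol
Product: 2 1-(benzyloxy)-4-bromobenzene
Conditions: BnBr, K2CO3, DMF, 60 °C
Reagents that add atoms: benzyl bromide, BrCc1ccccc1
Why: Williamson ether synthesis on the phenoxide; the benzyl ether survives every later step and leaves in step 19.

Step 2
Reactants: 2 1-(benzyloxy)-4-bromobenzene
Product: 5 [4-(benzyloxy)phenyl]boronic acid, via aryllithium 3 (not isolated), via boronate ester 4 (not isolated)
Conditions: n-BuLi, THF, −78 °C; B(OMe)3, −78 °C → rt; 1 M HCl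
Reagents that add atoms: trimethyl borate, COB(OC)OC; water, O
Why: Bromine–lithium exchange followed by borylation and hydrolysis is the standard arylboronic acid synthesis and does not touch the benzyl ether at −78 °C.

Step 3
Reactants: 2 1-(benzyloxy)-4-bromobenzene; 6 formaldehyde (used as dry paraformaldehyde)
Product: 8 [4-(benzyloxy)phenyl]methanol, via arylmagnesium bromide 7 (not isolated)
Conditions: Mg turnings, I2 (cat.), THF, 50 °C; (CH2O)n, 0 °C → rt; H2O
Reagents that add atoms: none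
Why: Grignard reaction: magnesium inserts into the C–Br bond and the arylmagnesium bromide adds to formaldehyde (carbonyl addition) to give the benzylic alcohol in one operation, the benzyl ether being inert.

Step 4
Reactants: 9 resorcinol; 10 3-chloropropanoic acid
Product: 12 7-hydroxychroman-4-one, via chloroketone 11 (not isolated)
Conditions: CF3SO3H, 80 °C; then 2 M NaOH, 0 °C → rt; H3O+
Reagents that add atoms: none
Why: Friedel–Crafts acylation para to one hydroxyl gives the aryl 2-chloroethyl ketone, and the ortho phenoxide then closes ring C by intramolecular Williamson alkylation.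

Step 5
Reactants: 12 7-hydroxychroman-4-one
Product: 13 7-(benzyloxy)chroman-4-one
Conditions: BnBr, K2CO3, DMF, rt
Reagents that add atoms: benzyl bromide, BrCc1ccccc1
Why: Williamson ether synthesis on the only phenol.

Step 6
Reactants: 13 7-(benzyloxy)chroman-4-one
Product: 14 7-(benzyloxy)-4H-chromen-4-one
Conditions: Pd(OCOCF3)2 (5 mol%), DMSO (10 mol%), O2 (1 atm), AcOH, 80 °C
Reagents that add atoms: none
Why: Pd(OCOCF3)2-catalysed aerobic α,β-dehydrogenation of a ketone (Stahl-type, enolate palladation then β-hydride elimination) gives the chromone; the aryl benzyl ether is inert to it.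

Step 7
Reactants: 14 7-(benzyloxy)-4H-chromen-4-one; 5 [4-(benzyloxy)phenyl]boronic acid
Product: 15 (2S)-7-(benzyloxy)-2-[4-(benzyloxy)phenyl]-2,3-dihydro-4H-chromen-4-one
Conditions: [Rh(OH)(cod)]2 (2 mol%), (S)-MeO-F12-BIPHEP (4.4 mol%), 5 (2 equiv), toluene/H2O, 25 °C
Reagents that add atoms: none
Why: Asymmetric 1,4-addition of an arylboronic acid to a chromone under [Rh(OH)(cod)]2/bisphosphine catalysis (Hayashi–Miyaura type) sets C2 as S by catalyst control under near-neutral conditions that avoid retro-oxa-Michael opening of the flavanone.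

Step 8
Reactants: 9 resorcinol
Product: 17 2-bromobenzene-1,3-diol, via tribromoresorcinol 16 (not isolated)
Conditions: Br2 (3.05 equiv), CHCl3, 0 °C → rt; then Na2SO3, NaOH, MeOH/H2O, rt
Reagents that add atoms: bromine, BrBr
Why: Exhaustive electrophilic bromination followed by selective sulfite debromination of the 4- and 6-positions (ipso-protonation para to a phenoxide) leaves the bromine between the two oxygens, the future C6 of the lower unit.

Step 9
Reactants: 17 2-bromobenzene-1,3-diol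
Product: 18 2-bromo-1,3-bis{[4-(trifluoromethyl)benzyl]oxy}benzene
Conditions: 4-(trifluoromethyl)benzyl bromide (2.2 equiv), K2CO3, DMF, 50 °C
Reagents that add atoms: 4-(trifluoromethyl)benzyl bromide, FC(F)(F)c1ccc(CBr)cc1
Why: Williamson ether synthesis; this para-substituted, electron-poor benzyl group offers no unhindered C–H to the [Ir(OMe)(cod)]2-derived borylation catalyst of step 10, has a benzylic C–H deactivated toward the rhodium carbenoid of step 14, and is still removed by hydrogenolysis in step 19.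

Step 10
Reactants: 18 2-bromo-1,3-bis{[4-(trifluoromethyl)benzyl]oxy}benzene
Product: 20 4-bromo-3,5-bis{[4-(trifluoromethyl)benzyl]oxy}phenol, via pinacol boronate 19 (not isolated)
Conditions: [Ir(OMe)(cod)]2 (1.5 mol%), 4,4'-di-tert-butyl-2,2'-bipyridine (3 mol%), B2pin2 (0.55 equiv), THF, 80 °C; then 30% H2O2, aq. NaOH, 0 °C
Reagents that add atoms: hydrogen peroxide, OO
Why: Sterically controlled C–H borylation with the [Ir(OMe)(cod)]2/bipyridine catalyst attacks the only C–H not ortho to a substituent (C5, para to bromine), and oxidation of the boronate (1,2-shift of aryl from boron to oxygen) gives the third ring-A oxygen, the future O1.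

Step 11
Reactants: 20 4-bromo-3,5-bis{[4-(trifluoromethyl)benzyl]oxy}phenol; 8 [4-(benzyloxy)phenyl]methanol
Product: 21 2-bromo-5-{[4-(benzyloxy)benzyl]oxy}-1,3-bis{[4-(trifluoromethyl)benzyl]oxy}benzene
Conditions: PPh3, DIAD, THF, 0 °C → rt
Reagents that add atoms: none
Why: Mitsunobu etherification of a phenol with a primary benzylic alcohol puts the B-ring benzyl group (future C2 and ring B) on the future O1.

Step 12
Reactants: 21 2-bromo-5-{[4-(benzyloxy)benzyl]oxy}-1,3-bis{[4-(trifluoromethyl)benzyl]oxy}benzene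
Product: 22 1-{[4-(benzyloxy)benzyl]oxy}-4-bromo-2-iodo-3,5-bis{[4-(trifluoromethyl)benzyl]oxy}benzene
Conditions: NIS (1.05 equiv), MeCN/CH2Cl2, 0 °C
Reagents that add atoms: N-iodosuccinimide, O=C1CCC(=O)N1I
Why: Electrophilic aromatic iodination of the trialkoxyarene can only occur at the two symmetry-equivalent free positions, both ortho to the B-ring benzyl ether, so a single mono-iodide forms.

Step 13
Reactants: 22 1-{[4-(benzyloxy)benzyl]oxy}-4-bromo-2-iodo-3,5-bis{[4-(trifluoromethyl)benzyl]oxy}benzene; 23 ethyl diazoacetate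
Product: 24 ethyl 2-[6-{[4-(benzyloxy)benzyl]oxy}-3-bromo-2,4-bis{[4-(trifluoromethyl)benzyl]oxy}phenyl]-2-diazoacetate
Conditions: Pd(PPh3)4 (5 mol%), Ag2CO3 (0.5 equiv), Et3N (1.3 equiv), 23 (1.5 equiv), toluene, 25 °C
Reagents that add atoms: none
Why: Pd(PPh3)4-catalysed cross-coupling of an aryl iodide with the C–H of ethyl diazoacetate keeps the diazo group, and zerovalent palladium inserts into C–I far faster than into the hindered, electron-rich C–Br at room temperature.

Step 14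
Reactants: 24 ethyl 2-[6-{[4-(benzyloxy)benzyl]oxy}-3-bromo-2,4-bis{[4-(trifluoromethyl)benzyl]oxy}phenyl]-2-diazoacetate
Product: 25 ethyl (2S,3R)-2-[4-(benzyloxy)phenyl]-5-bromo-4,6-bis{[4-(trifluoromethyl)benzyl]oxy}-2,3-dihydro-1-benzofuran-3-carboxylate
Conditions: Rh2(R-PTTL)4 (1 mol%; PTTL = N-phthaloyl-tert-leucinate), toluene, −60 °C
Reagents that add atoms: none
Why: Enantioselective intramolecular 1,5 C–H insertion of the rhodium carbenoid (Hashimoto/Davies type) into the hydridic para-alkoxybenzylic O–CH2 bond gives the cis-2-aryl-3-carboxylate, setting C2 and C3 by catalyst control; the other ortho ether is a para-CF3-benzyl group, whose benzylic C–H is electronically deactivated toward the electrophilic carbenoid.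

Step 15
Reactants: 25 ethyl (2S,3R)-2-[4-(benzyloxy)phenyl]-5-bromo-4,6-bis{[4-(trifluoromethyl)benzyl]oxy}-2,3-dihydro-1-benzofuran-3-carboxylate
Product: 26 {(2S,3S)-2-[4-(benzyloxy)phenyl]-5-bromo-4,6-bis{[4-(trifluoromethyl)benzyl]oxy}-2,3-dihydro-1-benzofuran-3-yl}methanol
Conditions: LiAlH4, THF, −20 °C; Fieser work-up
Reagents that add atoms: none
Why: Hydride reduction of the ester at low temperature gives the primary alcohol without epimerising the cis C3 centre (the descriptor changes only through priorities) and without touching the aryl bromide.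

Step 16
Reactants: 26 {(2S,3S)-2-[4-(benzyloxy)phenyl]-5-bromo-4,6-bis{[4-(trifluoromethyl)benzyl]oxy}-2,3-dihydro-1-benzofuran-3-yl}methanol
Product: 29 (2R,3R)-2-[4-(benzyloxy)phenyl]-6-bromo-5,7-bis{[4-(trifluoromethyl)benzyl]oxy}-3,4-dihydro-2H-chromen-3-ol, via mesylate 27 (not isolated), via phenonium ion 28 (not isolated)
Conditions: Ms2O (1.3 equiv), 2,6-lutidine (3 equiv), CH2Cl2, −40 °C; then (CF3)2CHOH/H2O 4:1, −40 → 25 °C; aq. NaHCO3
Reagents that add atoms: water, O
Why: Proposed new method: the primary mesylate ionises with anchimeric assistance from the trioxygenated ring A (ipso attack gives the spiro-cyclopropyl arenium ion 28, its charge carried by three ortho/para oxygens), and water opens the strained fused cyclopropane at the secondary carbon C3 anti to the migrating aryl carbon, so the aryl group has shifted 1,2 from C3 to the former CH2 (now C4), the furan ring has become the pyran ring, and inversion at C3 with C2 untouched converts cis-26 stereospecifically into the 2,3-cis (2R,3R) flavan-3-ol (the C2 aryl is gauche to the breaking bond and cannot migrate; the buffer prevents C2 ionisation); the closest known reactions are neophyl-type phenonium solvolyses that expand 1-indanylmethyl sulfonates to 2-tetralyl products and the aziridinium ring expansion of prolinols to 3-substituted piperidines, neither shown on a dihydrobenzofuran or used to make a flavan-3-ol.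

Step 17
Reactants: 29 (2R,3R)-2-[4-(benzyloxy)phenyl]-6-bromo-5,7-bis{[4-(trifluoromethyl)benzyl]oxy}-3,4-dihydro-2H-chromen-3-ol; 15 (2S)-7-(benzyloxy)-2-[4-(benzyloxy)phenyl]-2,3-dihydro-4H-chromen-4-one
Product: 31 (2S)-7-(benzyloxy)-2-[4-(benzyloxy)phenyl]-4-{(2R,3R)-2-[4-(benzyloxy)phenyl]-3-hydroxy-5,7-bis{[4-(trifluoromethyl)benzyl]oxy}-3,4-dihydro-2H-chromen-6-yl}-3,4-dihydro-2H-chromen-4-ol (C4 epimers), via dilithio species 30 (not isolated)
Conditions: n-BuLi (2.1 equiv), THF, −78 °C; then 15 premixed with LaCl3·2LiCl (1.1 equiv), −78 → −30 °C; H2O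
Reagents that add atoms: none
Why: After deprotonation of the 3-OH, bromine–lithium exchange gives the 2,6-dialkoxyaryllithium exactly at C6, which adds 1,2 to the flavanone carbonyl (LaCl3·2LiCl suppresses enolisation and ring-C opening); the new carbinol centre need not be controlled because it is planarised in step 18.

Step 18
Reactants: 31 (2S)-7-(benzyloxy)-2-[4-(benzyloxy)phenyl]-4-{(2R,3R)-2-[4-(benzyloxy)phenyl]-3-hydroxy-5,7-bis{[4-(trifluoromethyl)benzyl]oxy}-3,4-dihydro-2H-chromen-6-yl}-3,4-dihydro-2H-chromen-4-ol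
Product: 33 (2R,3R)-2-[4-(benzyloxy)phenyl]-6-{(2S,4S)-7-(benzyloxy)-2-[4-(benzyloxy)phenyl]-3,4-dihydro-2H-chromen-4-yl}-5,7-bis{[4-(trifluoromethyl)benzyl]oxy}-3,4-dihydro-2H-chromen-3-ol, via benzylic cation 32 (not isolated)
Conditions: Et3SiH (5 equiv), CF3CO2H (10 equiv), CH2Cl2, −40 → −20 °C; aq. NaHCO3
Reagents that add atoms: none
Why: Kursanov–Parnes ionic hydrogenation: the doubly benzylic, oxygen-stabilised cation 32 forms far more readily than any other cation in the molecule and takes hydride axially, trans to the pseudo-equatorial C2 aryl group, so the lower aryl group ends up equatorial and cis to it (4S, 2,4-cis), which is also the thermodynamically preferred arrangement.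

Step 19
Reactants: 33 (2R,3R)-2-[4-(benzyloxy)phenyl]-6-{(2S,4S)-7-(benzyloxy)-2-[4-(benzyloxy)phenyl]-3,4-dihydro-2H-chromen-4-yl}-5,7-bis{[4-(trifluoromethyl)benzyl]oxy}-3,4-dihydro-2H-chromen-3-ol
Product: 34 (2R,3R)-2-(4-hydroxyphenyl)-6-[(2S,4S)-7-hydroxy-2-(4-hydroxyphenyl)-3,4-dihydro-2H-chromen-4-yl]-3,4-dihydro-2H-chromene-3,5,7-triol (CNP0167324.1)
Conditions: H2 (1 atm), Pd(OH)2/C, THF/MeOH, rt
Reagents that add atoms: none
Why: Hydrogenolysis cleaves all five aryl benzyl-type ethers under neutral conditions that leave the cyclic benzylic ethers, the C4–aryl bond and all four stereocentres untouched, as is standard in proanthocyanidin endgames.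

## Compound list

1 | 4-bromophenol | Oc1ccc(Br)cc1 | starting material
2 | 1-(benzyloxy)-4-bromobenzene | Brc1ccc(OCc2ccccc2)cc1 | intermediate
3 | [4-(benzyloxy)phenyl]lithium | [Li]c1ccc(OCc2ccccc2)cc1 | intermediate
4 | dimethyl [4-(benzyloxy)phenyl]boronate | COB(OC)c1ccc(OCc2ccccc2)cc1 | intermediate
5 | [4-(benzyloxy)phenyl]boronic acid | OB(O)c1ccc(OCc2ccccc2)cc1 | intermediate
6 | formaldehyde | C=O | starting material
7 | [4-(benzyloxy)phenyl]magnesium bromide | Br[Mg]c1ccc(OCc2ccccc2)cc1 | intermediate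
8 | [4-(benzyloxy)phenyl]methanol | OCc1ccc(OCc2ccccc2)cc1 | intermediate
9 | resorcinol | Oc1cccc(O)c1 | starting material
10 | 3-chloropropanoic acid | OC(=O)CCCl | starting material
11 | 3-chloro-1-(2,4-dihydroxyphenyl)propan-1-one | O=C(CCCl)c1ccc(O)cc1O | intermediate
12 | 7-hydroxychroman-4-one | O=C1CCOc2cc(O)ccc12 | intermediate
13 | 7-(benzyloxy)chroman-4-one | O=C1CCOc2cc(OCc3ccccc3)ccc12 | intermediate
14 | 7-(benzyloxy)-4H-chromen-4-one | O=c1ccoc2cc(OCc3ccccc3)ccc12 | intermediate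
15 | (2S)-7-(benzyloxy)-2-[4-(benzyloxy)phenyl]-2,3-dihydro-4H-chromen-4-one | O=C1C[C@@H](c2ccc(OCc3ccccc3)cc2)Oc2cc(OCc3ccccc3)ccc12 | intermediate
16 | 2,4,6-tribromobenzene-1,3-diol | Oc1c(Br)cc(Br)c(O)c1Br | intermediate
17 | 2-bromobenzene-1,3-diol | Oc1cccc(O)c1Br | intermediate
18 | 2-bromo-1,3-bis{[4-(trifluoromethyl)benzyl]oxy}benzene | Brc1c(OCc2ccc(cc2)C(F)(F)F)cccc1OCc1ccc(cc1)C(F)(F)F | intermediate
19 | 2-(4-bromo-3,5-bis{[4-(trifluoromethyl)benzyl]oxy}phenyl)-4,4,5,5-tetramethyl-1,3,2-dioxaborolane | CC1(C)OB(OC1(C)C)c1cc(OCc2ccc(cc2)C(F)(F)F)c(Br)c(OCc2ccc(cc2)C(F)(F)F)c1 | intermediate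
20 | 4-bromo-3,5-bis{[4-(trifluoromethyl)benzyl]oxy}phenol | Oc1cc(OCc2ccc(cc2)C(F)(F)F)c(Br)c(OCc2ccc(cc2)C(F)(F)F)c1 | intermediate
21 | 2-bromo-5-{[4-(benzyloxy)benzyl]oxy}-1,3-bis{[4-(trifluoromethyl)benzyl]oxy}benzene | Brc1c(OCc2ccc(cc2)C(F)(F)F)cc(OCc2ccc(OCc3ccccc3)cc2)cc1OCc1ccc(cc1)C(F)(F)F | intermediate
22 | 1-{[4-(benzyloxy)benzyl]oxy}-4-bromo-2-iodo-3,5-bis{[4-(trifluoromethyl)benzyl]oxy}benzene | Brc1c(OCc2ccc(cc2)C(F)(F)F)cc(OCc2ccc(OCc3ccccc3)cc2)c(I)c1OCc1ccc(cc1)C(F)(F)F | intermediate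
23 | ethyl diazoacetate | CCOC(=O)C=[N+]=[N-] | starting material
24 | ethyl 2-[6-{[4-(benzyloxy)benzyl]oxy}-3-bromo-2,4-bis{[4-(trifluoromethyl)benzyl]oxy}phenyl]-2-diazoacetate | CCOC(=O)C(=[N+]=[N-])c1c(OCc2ccc(OCc3ccccc3)cc2)cc(OCc2ccc(cc2)C(F)(F)F)c(Br)c1OCc1ccc(cc1)C(F)(F)F | intermediate
25 | ethyl (2S,3R)-2-[4-(benzyloxy)phenyl]-5-bromo-4,6-bis{[4-(trifluoromethyl)benzyl]oxy}-2,3-dihydro-1-benzofuran-3-carboxylate (cis) | CCOC(=O)[C@H]1[C@@H](c2ccc(OCc3ccccc3)cc2)Oc4cc(OCc5ccc(cc5)C(F)(F)F)c(Br)c(OCc6ccc(cc6)C(F)(F)F)c14 | intermediate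
26 | {(2S,3S)-2-[4-(benzyloxy)phenyl]-5-bromo-4,6-bis{[4-(trifluoromethyl)benzyl]oxy}-2,3-dihydro-1-benzofuran-3-yl}methanol (cis) | OC[C@H]1[C@@H](c2ccc(OCc3ccccc3)cc2)Oc4cc(OCc5ccc(cc5)C(F)(F)F)c(Br)c(OCc6ccc(cc6)C(F)(F)F)c14 | intermediate
27 | {(2S,3S)-2-[4-(benzyloxy)phenyl]-5-bromo-4,6-bis{[4-(trifluoromethyl)benzyl]oxy}-2,3-dihydro-1-benzofuran-3-yl}methyl methanesulfonate | CS(=O)(=O)OC[C@H]1[C@@H](c2ccc(OCc3ccccc3)cc2)Oc4cc(OCc5ccc(cc5)C(F)(F)F)c(Br)c(OCc6ccc(cc6)C(F)(F)F)c14 | intermediate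
28 | phenonium ion (spiro-cyclopropyl arenium cation bridging C3 and the former CH2, drawn as its para-oxocarbenium form; methanesulfonate salt) | [C@H]1(c4ccc(OCc5ccccc5)cc4)OC2=CC(=[O+]Cc4ccc(cc4)C(F)(F)F)C(Br)=C(OCc4ccc(cc4)C(F)(F)F)[C@@]23C[C@@H]13.CS(=O)(=O)[O-] | intermediate
29 | (2R,3R)-2-[4-(benzyloxy)phenyl]-6-bromo-5,7-bis{[4-(trifluoromethyl)benzyl]oxy}-3,4-dihydro-2H-chromen-3-ol | Brc1c(OCc3ccc(cc3)C(F)(F)F)cc2c(c1OCc4ccc(cc4)C(F)(F)F)C[C@@H](O)[C@@H](c5ccc(OCc6ccccc6)cc5)O2 | intermediate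
30 | C6-lithio, 3-O-lithio derivative of 29 | [Li]c1c(OCc3ccc(cc3)C(F)(F)F)cc2c(c1OCc4ccc(cc4)C(F)(F)F)C[C@@H](O[Li])[C@@H](c5ccc(OCc6ccccc6)cc5)O2 | intermediate
31 | (2S)-7-(benzyloxy)-2-[4-(benzyloxy)phenyl]-4-{(2R,3R)-2-[4-(benzyloxy)phenyl]-3-hydroxy-5,7-bis{[4-(trifluoromethyl)benzyl]oxy}-3,4-dihydro-2H-chromen-6-yl}-3,4-dihydro-2H-chromen-4-ol (C4 epimers) | OC1(C[C@@H](c2ccc(OCc3ccccc3)cc2)Oc4cc(OCc5ccccc5)ccc14)c6c(OCc7ccc(cc7)C(F)(F)F)cc8c(c6OCc9ccc(cc9)C(F)(F)F)C[C@@H](O)[C@@H](c2ccc(OCc3ccccc3)cc2)O8 | intermediate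
32 | upper-unit C4 benzylic cation (trifluoroacetate salt) | c5ccccc5COc1ccc([C@@H]2C[C+](c3c(OCc6ccc(cc6)C(F)(F)F)cc4c(c3OCc7ccc(cc7)C(F)(F)F)C[C@@H](O)[C@@H](c3ccc(OCc8ccccc8)cc3)O4)c3ccc(OCc9ccccc9)cc3O2)cc1.[O-]C(=O)C(F)(F)F | intermediate
33 | (2R,3R)-2-[4-(benzyloxy)phenyl]-6-{(2S,4S)-7-(benzyloxy)-2-[4-(benzyloxy)phenyl]-3,4-dihydro-2H-chromen-4-yl}-5,7-bis{[4-(trifluoromethyl)benzyl]oxy}-3,4-dihydro-2H-chromen-3-ol | c5ccccc5COc1ccc([C@@H]2C[C@H](c3c(OCc6ccc(cc6)C(F)(F)F)cc4c(c3OCc7ccc(cc7)C(F)(F)F)C[C@@H](O)[C@@H](c3ccc(OCc8ccccc8)cc3)O4)c3ccc(OCc9ccccc9)cc3O2)cc1 | intermediate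
34 | (2R,3R)-2-(4-hydroxyphenyl)-6-[(2S,4S)-7-hydroxy-2-(4-hydroxyphenyl)-3,4-dihydro-2H-chromen-4-yl]-3,4-dihydro-2H-chromene-3,5,7-triol | Oc1ccc([C@@H]2C[C@H](c3c(O)cc4c(c3O)C[C@@H](O)[C@@H](c3ccc(O)cc3)O4)c3ccc(O)cc3O2)cc1 | target

## Step count and risks

Total: 19 steps. Longest linear sequence: 12 steps (steps 8 to 19, from resorcinol 9 through 17, 18, 20, 21, 22, 24, 25, 26, 29, 31 and 33 to 34).

The three steps most likely to fail:

Step 16 (the proposed ring expansion). The risks are capture of the phenonium ion at the primary carbon, which only returns 26, and ionisation at C2. The fallback uses known chemistry; it sets out from phenol 20 and bromide 2 and comes back at 29, so it also bypasses steps 11 to 15. Bromide 2 is lithiated as in step 2 (n-BuLi, THF, −78 °C) to aryllithium 3, which is added to acrolein to give, after aqueous work-up, racemic 1-[4-(benzyloxy)phenyl]prop-2-en-1-ol F1. Sharpless kinetic resolution (Ti(OiPr)4, the diisopropyl tartrate antipode that epoxidises the (R)-alcohol, t-BuOOH, molecular sieves, CH2Cl2, −20 °C) gives the erythro epoxy alcohol (S)-[4-(benzyloxy)phenyl][(2R)-oxiran-2-yl]methanol F2. Mitsunobu etherification of F2 with 20 (PPh3, DIAD, inversion at the carbinol carbon) gives the epoxy ether (2R)-2-[(R)-[4-(benzyloxy)phenyl](4-bromo-3,5-bis{[4-(trifluoromethyl)benzyl]oxy}phenoxy)methyl]oxirane F3. A 6-endo Friedel–Crafts epoxide–arene cyclisation at the terminal epoxide carbon ((CF3)2CHOH, rt, or BF3·OEt2, CH2Cl2, −78 °C) closes ring C and gives 29 with both centres retained. Its costs are the 50% ceiling of the resolution and the acid-sensitive benzylic ether in F3.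

Step 13 (diazoester coupling at an iodide flanked by two alkoxy groups). The fallback sets out from 22 and comes back at 24. Zinc and ethyl bromoacetate give the Reformatsky reagent (2-ethoxy-2-oxoethyl)zinc bromide F4, which undergoes Negishi coupling with 22 (Pd2(dba)3, XPhos, THF, rt, iodide-selective) to give ethyl 2-[6-{[4-(benzyloxy)benzyl]oxy}-3-bromo-2,4-bis{[4-(trifluoromethyl)benzyl]oxy}phenyl]acetate F5. Diazo transfer (4-acetamidobenzenesulfonyl azide, DBU, MeCN, 0 °C) then gives 24.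

Step 17 (addition of a hindered aryllithium to an enolisable flavanone). The fallback sets out from 15 and 29 and comes back at 33, replacing carbonyl addition by cross-coupling. Ketone 15 is converted (KN(SiMe3)2, PhNTf2, THF, −78 °C) into the enol triflate (2S)-7-(benzyloxy)-2-[4-(benzyloxy)phenyl]-2H-chromen-4-yl trifluoromethanesulfonate F6. Dilithio species 30 (from 29 as in step 17) is transmetalated with ZnCl2 to the arylzinc chloride F7. Negishi coupling of F6 with F7 (Pd(OAc)2, SPhos, THF, 50 °C) gives the 4-aryl-2H-chromene (2R,3R)-2-[4-(benzyloxy)phenyl]-6-{(2S)-7-(benzyloxy)-2-[4-(benzyloxy)phenyl]-2H-chromen-4-yl}-5,7-bis{[4-(trifluoromethyl)benzyl]oxy}-3,4-dihydro-2H-chromen-3-ol F8. Et3SiH/CF3CO2H protonates F8 at C3 to the same cation 32 and delivers 33.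

Further compounds
F1 | step 16 | rac-1-[4-(benzyloxy)phenyl]prop-2-en-1-ol | OC(C=C)c1ccc(OCc2ccccc2)cc1
F2 | step 16 | (S)-[4-(benzyloxy)phenyl][(2R)-oxiran-2-yl]methanol | O[C@H]([C@H]1CO1)c1ccc(OCc2ccccc2)cc1
F3 | step 16 | (2R)-2-[(R)-[4-(benzyloxy)phenyl](4-bromo-3,5-bis{[4-(trifluoromethyl)benzyl]oxy}phenoxy)methyl]oxirane | Brc1c(OCc2ccc(cc2)C(F)(F)F)cc(O[C@@H]([C@H]2CO2)c2ccc(OCc3ccccc3)cc2)cc1OCc1ccc(cc1)C(F)(F)F
F4 | step 13 | (2-ethoxy-2-oxoethyl)zinc bromide | CCOC(=O)C[Zn]Br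
F5 | step 13 | ethyl 2-[6-{[4-(benzyloxy)benzyl]oxy}-3-bromo-2,4-bis{[4-(trifluoromethyl)benzyl]oxy}phenyl]acetate | CCOC(=O)Cc1c(OCc2ccc(OCc3ccccc3)cc2)cc(OCc2ccc(cc2)C(F)(F)F)c(Br)c1OCc1ccc(cc1)C(F)(F)F
F6 | step 17 | (2S)-7-(benzyloxy)-2-[4-(benzyloxy)phenyl]-2H-chromen-4-yl trifluoromethanesulfonate | FC(F)(F)S(=O)(=O)OC1=C[C@@H](c2ccc(OCc3ccccc3)cc2)Oc2cc(OCc3ccccc3)ccc12
F7 | step 17 | C6-(chlorozincio), 3-O-lithio derivative of 29 | Cl[Zn]c1c(OCc3ccc(cc3)C(F)(F)F)cc2c(c1OCc4ccc(cc4)C(F)(F)F)C[C@@H](O[Li])[C@@H](c5ccc(OCc6ccccc6)cc5)O2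
F8 | step 17 | (2R,3R)-2-[4-(benzyloxy)phenyl]-6-{(2S)-7-(benzyloxy)-2-[4-(benzyloxy)phenyl]-2H-chromen-4-yl}-5,7-bis{[4-(trifluoromethyl)benzyl]oxy}-3,4-dihydro-2H-chromen-3-ol | c5ccccc5COc1ccc([C@@H]2C=C(c3c(OCc6ccc(cc6)C(F)(F)F)cc4c(c3OCc7ccc(cc7)C(F)(F)F)C[C@@H](O)[C@@H](c3ccc(OCc8ccccc8)cc3)O4)c3ccc(OCc9ccccc9)cc3O2)cc1
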